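**Retrosynthetic overview**
1. The target is opened at the C3 dienoate ester and the C12 acetate. The 3α-OH comes from singlet-oxygen addition to a ring A diene (C10=C1–C2=C3), and the C9=C10 and C1=C2 bonds from two dehydrogenations of the C8 ketone.
2. The C7 carbinol comes from addition of a 2-lithioallyl silyl ether to a C7 ketone (C8 masked as a dioxolane), on the face opposite the axial C5 methyl.
3. The strategy rests on quaternary C5: it carries methyl C14 and is joined through C6 to C7, which is α to the C8 ketone in ring B. The C5–C6 bond is therefore made by iron-hydride hydrogen-atom transfer to an exocyclic C5=C14 methylene on ring A, followed by 6-endo addition of the tertiary C5 radical to C6 of a 2-silyloxy enone.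
4. The cyclisation precursor comes from Weinreb acylation of a (3-methyl-2-methylenecyclohexyl)methyl Grignard reagent. C10 is set by proline-catalysed hydroxymethylation of cyclohexanone and C4 by kinetic protonation of a regiodefined enolate. The cis ketone is never base-equilibrated, because equilibration through the trans isomer would interconvert its enantiomers.
5. Ring order: ring A is bought as cyclohexanone; ring B is closed in the key step.

Key step: step 10

Remark on the chemistry: D-proline is assumed to give the (R)-aldol 2, the mirror image of the L-proline product. Eremophilane numbering is used throughout (ring A = C1–C5, C10; ring B = C5–C10; C14 on C5, C15 on C4, C11–C13 on C7); β is the face of C14.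

Step 1
Reactants: 1 cyclohexanone
Product: 2 (R)-2-(hydroxymethyl)cyclohexan-1-one
Conditions: D-proline (10 mol%), 37% aq. HCHO, DMSO, rt
Reagents that add atoms: formaldehyde C=O
Why: Proline-catalysed enamine aldol reaction with formaldehyde (asymmetric α-hydroxymethylation), in which hydrogen bonding of the carboxylic acid to formaldehyde fixes the enamine face attacked and so sets C10 (R), the centre from which C4, C5, C7 and C3 are later derived.

Step 2
Reactants: 2 (R)-2-(hydroxymethyl)cyclohexan-1-one
Product: 3 (R)-2-{[(tert-butyldimethylsilyl)oxy]methyl}cyclohexan-1-one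
Conditions: TBSCl, imidazole, CH2Cl2, 0 °C
Reagents that add atoms: tert-butyldimethylsilyl chloride CC(C)(C)[Si](C)(C)Cl
Why: Silylation of the primary alcohol under mild base, which blocks retro-aldol and dehydration of the aldol and should leave C10 unchanged.

Step 3
Reactants: 3 (R)-2-{[(tert-butyldimethylsilyl)oxy]methyl}cyclohexan-1-one
Product: 6 (R)-2-{[(tert-butyldimethylsilyl)oxy]methyl}-6-methylidenecyclohexan-1-one, via Mannich base 4 (not isolated), via ammonium iodide 5 (not isolated)
Conditions: LiN(i-Pr)2, THF, −78 °C; Me2N=CH2+ I−, −78 → 0 °C; MeI, rt; aq. NaHCO3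
Reagents that add atoms: N,N-dimethylmethyleneiminium iodide C=[N+](C)C.[I-]
Why: Kinetic deprotonation at the unsubstituted α-carbon (C4) leaves C10 untouched, and the Mannich reaction followed by Hofmann-type elimination of the quaternised amine gives the exocyclic enone (α-methylenation).

Step 4
Reactants: 6 (R)-2-{[(tert-butyldimethylsilyl)oxy]methyl}-6-methylidenecyclohexan-1-one
Product: 8 (2R,6R)-2-{[(tert-butyldimethylsilyl)oxy]methyl}-6-methylcyclohexan-1-one, via lithium enolate 7 (not isolated)
Conditions: LiBH(s-Bu)3, THF, −78 °C; then AcOH, −78 °C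
Reagents that add atoms: none
Why: Conjugate reduction gives the C4 enolate regiospecifically, and kinetic axial protonation anti to the C10 side chain should set C4 cis to it, the same facial rule that makes alkylation of 6-substituted cyclohexanone enolates trans, here with hydrogen as the electrophile.

Step 5
Reactants: 8 (2R,6R)-2-{[(tert-butyldimethylsilyl)oxy]methyl}-6-methylcyclohexan-1-one
Product: 9 tert-butyl{[(1S,3R)-3-methyl-2-methylidenecyclohexyl]methoxy}dimethylsilane
Conditions: Cp2TiMe2, toluene, 65 °C, dark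
Reagents that add atoms: dimethyltitanocene C[Ti](C)(C1C=CC=C1)C1C=CC=C1
Why: Petasis methylenation through the titanium methylidene is non-basic, so the cis ketone should be neither epimerised nor β-eliminated while C5=C14 is formed.

Step 6
Reactants: 9 tert-butyl{[(1S,3R)-3-methyl-2-methylidenecyclohexyl]methoxy}dimethylsilane
Product: 10 (1S,3R)-1-(bromomethyl)-3-methyl-2-methylidenecyclohexane
Conditions: Ph3PBr2, CH2Cl2, 0 °C → rt
Reagents that add atoms: dibromotriphenylphosphorane BrP(Br)(c1ccccc1)(c1ccccc1)c1ccccc1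
Why: Direct silyl ether to bromide conversion through an alkoxyphosphonium ion and SN2 displacement by bromide at the primary carbon C9, with no stereocentre involved.

Step 7
Reactants: 11 pyruvic acid
Product: 12 N-methoxy-N-methyl-2-oxopropanamide
Conditions: MeNHOMe·HCl, EDC·HCl, N-methylmorpholine, CH2Cl2, 0 °C → rt
Reagents that add atoms: N,O-dimethylhydroxylamine hydrochloride CNOC.Cl
Why: Carbodiimide amide coupling gives the Weinreb amide of the α-keto acid.

Step 8
Reactants: 12 N-methoxy-N-methyl-2-oxopropanamide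
Product: 13 2-[(tert-butyldimethylsilyl)oxy]-N-methoxy-N-methylprop-2-enamide
Conditions: TBSOTf, Et3N, CH2Cl2, 0 °C
Reagents that add atoms: tert-butyldimethylsilyl trifluoromethanesulfonate CC(C)(C)[Si](C)(C)OS(=O)(=O)C(F)(F)F
Why: Soft enolisation to the silyl enol ether, whose regiochemistry is unambiguous because the methyl group is the only enolisable position.

Step 9
Reactants: 10 (1S,3R)-1-(bromomethyl)-3-methyl-2-methylidenecyclohexane; 13 2-[(tert-butyldimethylsilyl)oxy]-N-methoxy-N-methylprop-2-enamide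
Product: 15 3-[(tert-butyldimethylsilyl)oxy]-1-[(1R,3R)-3-methyl-2-methylidenecyclohexyl]but-3-en-2-one, via Grignard reagent 14 (not isolated)
Conditions: Mg, THF, rt; then 13, −78 → 0 °C; aq. NH4Cl
Reagents that add atoms: none
Why: Weinreb ketone synthesis, in which the chelated tetrahedral intermediate stops over-addition and the electron-rich silyl enol ether disfavours conjugate addition, so the 2-silyloxy enone should form with the silyloxy group fixed on C7 and C10 unaffected.

Step 10
Reactants: 15 3-[(tert-butyldimethylsilyl)oxy]-1-[(1R,3R)-3-methyl-2-methylidenecyclohexyl]but-3-en-2-one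
Product: 16 (3S,4aS,5R,8aR)-3-[(tert-butyldimethylsilyl)oxy]-4a,5-dimethyloctahydronaphthalen-2(1H)-one
Conditions: Fe(acac)3 (30 mol%), PhSiH3, EtOH/(CH2OH)2 (5:1, 0.02 M), 60 °C
Reagents that add atoms: none
Why: The hydride of trivalent iron formed from Fe(acac)3 and PhSiH3 transfers a hydrogen atom to C14 of the exocyclic methylene, the nucleophilic tertiary C5 radical adds to C6 (the unsubstituted β-carbon of the 2-silyloxy enone), and the captodative C7 radical is reduced by divalent iron and protonated by ethanol, which regenerates trivalent iron. The closest known reaction is the iron-hydride hydrogen-atom-transfer reductive coupling of an alkene with an enone (Giese-type radical conjugate addition), used here intramolecularly. Ring B closes in the 6-endo-trig mode, because the carbonyl C8 lies inside the C10–C9–C8 tether and C6 is the polarity-matched terminus. C5 is set by a chair-like transition state in which the C4 methyl and the C10 chain stay equatorial on ring A, so the new C5–C6 bond is equatorial and C14 ends axial, cis to the C4 methyl and trans to H-10 (trans-decalin); C7 should form mainly as the equatorial silyl ether, but its configuration is immaterial because it is oxidised in step 13. The step needs facial selectivity at the planar C5 radical, which the cis-2,6 arrangement from steps 1 and 4 secures, and hydrogen-atom transfer to the electron-rich 1,1-disubstituted alkene in preference to the electron-poor enone, which the polarity of the iron hydride secures.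

Step 11
Reactants: 16 (3S,4aS,5R,8aR)-3-[(tert-butyldimethylsilyl)oxy]-4a,5-dimethyloctahydronaphthalen-2(1H)-one
Product: 17 7α-[(tert-butyldimethylsilyl)oxy]-8,8-(ethylenedioxy)-4β,5β-dimethyl-10α-H-decalin
Conditions: TMSOCH2CH2OTMS, TMSOTf (cat.), CH2Cl2, −78 → −20 °C
Reagents that add atoms: 1,2-bis(trimethylsilyloxy)ethane C[Si](C)(C)OCCO[Si](C)(C)C
Why: Silyl-transfer ketalisation under aprotic low-temperature conditions should mask C8 without cleaving the silyl ether or isomerising the α-oxygenated ketone.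

Step 12
Reactants: 17 7α-[(tert-butyldimethylsilyl)oxy]-8,8-(ethylenedioxy)-4β,5β-dimethyl-10α-H-decalin
Product: 18 8,8-(ethylenedioxy)-4β,5β-dimethyl-10α-H-decalin-7α-ol
Conditions: Bu4NF, THF, rt
Reagents that add atoms: none
Why: Fluoride desilylation frees the C7 alcohol while the ketal is inert to fluoride.

Step 13
Reactants: 18 8,8-(ethylenedioxy)-4β,5β-dimethyl-10α-H-decalin-7α-ol
Product: 19 8,8-(ethylenedioxy)-4β,5β-dimethyl-10α-H-decalin-7-one
Conditions: Dess–Martin periodinane, CH2Cl2, rt
Reagents that add atoms: none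
Why: Dess–Martin oxidation gives a C7 ketone that cannot enolise toward the ketal carbon C8, so the carbonyl is regiochemically fixed and the mixed C7 centre is removed.

Step 14
Reactants: 20 2-bromoprop-2-en-1-ol
Product: 21 [(2-bromoprop-2-en-1-yl)oxy]tri(propan-2-yl)silane
Conditions: TIPSCl, imidazole, CH2Cl2, rt
Reagents that add atoms: triisopropylsilyl chloride CC(C)[Si](Cl)(C(C)C)C(C)C
Why: Silylation of the allylic alcohol with a bulky silyl group that should resist oxygen-to-carbon silyl migration in the derived vinyllithium and survive the later acid, base and oxidant steps.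

Step 15
Reactants: 19 8,8-(ethylenedioxy)-4β,5β-dimethyl-10α-H-decalin-7-one; 21 [(2-bromoprop-2-en-1-yl)oxy]tri(propan-2-yl)silane
Product: 23 8,8-(ethylenedioxy)-4β,5β-dimethyl-7α-{3-[(triisopropylsilyl)oxy]prop-1-en-2-yl}-10α-H-decalin-7β-ol, via vinyllithium 22 (not isolated)
Conditions: 21, t-BuLi (2 equiv), Et2O, −78 °C; then 19, −78 °C
Reagents that add atoms: none
Why: Bromine–lithium exchange and 1,2-addition of the vinyllithium, which should attack C7 equatorially on the face opposite the syn-axial C5 methyl (as in 3,3,5-trimethylcyclohexanone), giving the axial 7β-hydroxyl cis to C14.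

Step 16
Reactants: 23 8,8-(ethylenedioxy)-4β,5β-dimethyl-7α-{3-[(triisopropylsilyl)oxy]prop-1-en-2-yl}-10α-H-decalin-7β-ol
Product: 24 7β-hydroxy-4β,5β-dimethyl-7α-{3-[(triisopropylsilyl)oxy]prop-1-en-2-yl}-10α-H-decalin-8-one
Conditions: 1 M HCl, THF, rt
Reagents that add atoms: water O
Why: Acid-catalysed acetal hydrolysis returns the C8 ketone; the triisopropylsilyl ether should tolerate dilute acid and ionisation of the tertiary allylic alcohol is disfavoured by the adjacent carbonyl carbon.

Step 17
Reactants: 24 7β-hydroxy-4β,5β-dimethyl-7α-{3-[(triisopropylsilyl)oxy]prop-1-en-2-yl}-10α-H-decalin-8-one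
Product: 25 7β-hydroxy-12-[(triisopropylsilyl)oxy]eremophila-9,11(13)-dien-8-one
Conditions: IBX, DMSO, 70 °C
Reagents that add atoms: none
Why: IBX dehydrogenation of the ketone; C7 is quaternary, so only C9 can enolise and the double bond must form at C9=C10, which also removes the relay centre C10.

Step 18
Reactants: 25 7β-hydroxy-12-[(triisopropylsilyl)oxy]eremophila-9,11(13)-dien-8-one
Product: 27 7β-hydroxy-12-[(triisopropylsilyl)oxy]eremophila-1,9,11(13)-trien-8-one, via silyl dienol ether 26 (not isolated)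
Conditions: TMSOTf, Et3N, CH2Cl2, 0 °C; then DDQ, CH2Cl2, 0 °C; 1 M HCl work-up
Reagents that add atoms: none
Why: Soft γ-enolisation at C1 gives the extended silyl dienol ether and DDQ abstracts hydride from C2 (dehydrogenation through the dienol ether), giving the linear C9=C10–C1=C2 dienone because C7 has no hydrogen for a cross-conjugated isomer; the acidic work-up frees the tertiary silyl ether.

Step 19
Reactants: 27 7β-hydroxy-12-[(triisopropylsilyl)oxy]eremophila-1,9,11(13)-trien-8-one
Product: 29 7β-hydroxy-12-[(triisopropylsilyl)oxy]eremophila-1(10),2,11(13)-trien-8-one, via potassium trienolate 28 (not isolated)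
Conditions: KOt-Bu (3 equiv), THF/t-BuOH, 0 °C; then cold aq. AcOH
Reagents that add atoms: none
Why: Deconjugative protonation: tert-butoxide removes the ε-hydrogen at C3 (and the hydroxyl proton), and kinetic protonation of the trienolate at the α-carbon C9 places a homoannular C10=C1–C2=C3 diene in ring A without touching C4, C5 or C7.

Step 20
Reactants: 29 7β-hydroxy-12-[(triisopropylsilyl)oxy]eremophila-1(10),2,11(13)-trien-8-one
Product: 32 3α,7β-dihydroxy-12-[(triisopropylsilyl)oxy]eremophila-1,9,11(13)-trien-8-one, via endoperoxide 30 (not isolated), via hydroperoxide 31 (not isolated)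
Conditions: O2, tetraphenylporphyrin (cat.), visible light, CH2Cl2, −30 °C; DBU (cat.), −30 → 0 °C; PPh3, 0 °C
Reagents that add atoms: oxygen O=O
Why: Singlet-oxygen [4+2] cycloaddition to the ring A diene from the α face (opposite the C5 and C4 methyls), E1cB opening from the acidic C9–H to restore the C9=C10–C1=C2 dienone, and phosphine reduction of the C3 hydroperoxide; the facial preference of the cycloaddition sets the 3α (3S) carbinol trans to the C4 methyl.

Step 21
Reactants: 33 (R)-2-methylbutanoic acid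
Product: 34 (R)-2-methylbutan-1-ol
Conditions: LiAlH4, Et2O, 0 °C → rt
Reagents that add atoms: none
Why: Hydride reduction of the acid to the primary alcohol, which does not involve the stereocentre.

Step 22
Reactants: 34 (R)-2-methylbutan-1-ol
Product: 36 (2E,4R)-2,4-dimethylhex-2-enal, via aldehyde 35 (not isolated)
Conditions: (COCl)2, DMSO, i-Pr2NEt, CH2Cl2, −78 °C; then Ph3P=C(Me)CHO, CH2Cl2, reflux
Reagents that add atoms: 2-(triphenylphosphoranylidene)propanal CC(C=O)=P(c1ccccc1)(c1ccccc1)c1ccccc1
Why: Swern oxidation then Wittig reaction with a stabilised ylide, which should give the (E)-trisubstituted enal; the α-branched aldehyde is used without isolation under near-neutral conditions to protect its stereocentre.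

Step 23
Reactants: 36 (2E,4R)-2,4-dimethylhex-2-enal
Product: 37 ethyl (2E,4E,6R)-4,6-dimethylocta-2,4-dienoate
Conditions: (EtO)2P(O)CH2CO2Et, NaH, THF, 0 °C → rt
Reagents that add atoms: triethyl phosphonoacetate CCOC(=O)CP(=O)(OCC)OCC
Why: Horner–Wadsworth–Emmons olefination, which should be (E)-selective for the new disubstituted double bond.

Step 24
Reactants: 37 ethyl (2E,4E,6R)-4,6-dimethylocta-2,4-dienoate
Product: 38 (2E,4E,6R)-4,6-dimethylocta-2,4-dienoic acid
Conditions: LiOH, THF/MeOH/H2O, rt; then 1 M HCl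
Reagents that add atoms: lithium hydroxide [Li+].[OH-]
Why: Ester saponification; the stereocentre is remote from any acidic position and the diene geometry is not at risk.

Step 25
Reactants: 32 3α,7β-dihydroxy-12-[(triisopropylsilyl)oxy]eremophila-1,9,11(13)-trien-8-one; 38 (2E,4E,6R)-4,6-dimethylocta-2,4-dienoic acid
Product: 39 7β-hydroxy-8-oxo-12-[(triisopropylsilyl)oxy]eremophila-1,9,11(13)-trien-3α-yl (2E,4E,6R)-4,6-dimethylocta-2,4-dienoate
Conditions: 38, 2,4,6-trichlorobenzoyl chloride, Et3N, THF, rt; then 32, DMAP, toluene, rt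
Reagents that add atoms: none
Why: Yamaguchi esterification acylates the secondary allylic 3α-hydroxyl at oxygen (retention at C3), while the hindered tertiary 7β-hydroxyl next to the ketone should not react.

Step 26
Reactants: 39 7β-hydroxy-8-oxo-12-[(triisopropylsilyl)oxy]eremophila-1,9,11(13)-trien-3α-yl (2E,4E,6R)-4,6-dimethylocta-2,4-dienoate
Product: 40 7β,12-dihydroxy-8-oxoeremophila-1,9,11(13)-trien-3α-yl (2E,4E,6R)-4,6-dimethylocta-2,4-dienoate
Conditions: HF·pyridine, pyridine, THF, 0 °C → rt
Reagents that add atoms: none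
Why: Buffered fluoride desilylation frees the primary allylic alcohol without the basic conditions that could deconjugate the dienone or displace the allylic ester.

Step 27
Reactants: 40 7β,12-dihydroxy-8-oxoeremophila-1,9,11(13)-trien-3α-yl (2E,4E,6R)-4,6-dimethylocta-2,4-dienoate
Product: 41 12-acetoxy-7β-hydroxy-8-oxoeremophila-1,9,11(13)-trien-3α-yl (2E,4E,6R)-4,6-dimethylocta-2,4-dienoate
Conditions: Ac2O, pyridine, CH2Cl2, 0 °C
Reagents that add atoms: acetic anhydride CC(=O)OC(C)=O
Why: Acetylation of the primary allylic alcohol, selective over the tertiary α-ketol hydroxyl on steric grounds, should give the target.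

**Compound list**
1 | cyclohexanone | O=C1CCCCC1 | starting material
2 | (R)-2-(hydroxymethyl)cyclohexan-1-one | O=C1CCCC[C@@H]1CO | intermediate
3 | (R)-2-{[(tert-butyldimethylsilyl)oxy]methyl}cyclohexan-1-one | O=C1CCCC[C@@H]1CO[Si](C)(C)C(C)(C)C | intermediate
4 | (2R)-2-{[(tert-butyldimethylsilyl)oxy]methyl}-6-[(dimethylamino)methyl]cyclohexan-1-one (C6 epimers) | O=C1C(CN(C)C)CCC[C@@H]1CO[Si](C)(C)C(C)(C)C | intermediate (not isolated)
5 | trimethylammonium iodide of 4 | O=C1C(C[N+](C)(C)C)CCC[C@@H]1CO[Si](C)(C)C(C)(C)C.[I-] | intermediate (not isolated)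
6 | (R)-2-{[(tert-butyldimethylsilyl)oxy]methyl}-6-methylidenecyclohexan-1-one | O=C1C(=C)CCC[C@@H]1CO[Si](C)(C)C(C)(C)C | intermediate
7 | lithium (6R)-6-{[(tert-butyldimethylsilyl)oxy]methyl}-2-methylcyclohex-1-en-1-olate | [Li+].[O-]C1=C(C)CCC[C@@H]1CO[Si](C)(C)C(C)(C)C | intermediate (not isolated)
8 | (2R,6R)-2-{[(tert-butyldimethylsilyl)oxy]methyl}-6-methylcyclohexan-1-one (cis) | O=C1[C@H](C)CCC[C@@H]1CO[Si](C)(C)C(C)(C)C | intermediate
9 | tert-butyl{[(1S,3R)-3-methyl-2-methylidenecyclohexyl]methoxy}dimethylsilane (cis) | C=C1[C@H](C)CCC[C@@H]1CO[Si](C)(C)C(C)(C)C | intermediate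
10 | (1S,3R)-1-(bromomethyl)-3-methyl-2-methylidenecyclohexane (cis) | C=C1[C@H](C)CCC[C@@H]1CBr | intermediate
11 | pyruvic acid | CC(=O)C(=O)O | starting material
12 | N-methoxy-N-methyl-2-oxopropanamide | CC(=O)C(=O)N(C)OC | intermediate
13 | 2-[(tert-butyldimethylsilyl)oxy]-N-methoxy-N-methylprop-2-enamide | C=C(O[Si](C)(C)C(C)(C)C)C(=O)N(C)OC | intermediate
14 | {[(1S,3R)-3-methyl-2-methylidenecyclohexyl]methyl}magnesium bromide | C=C1[C@H](C)CCC[C@@H]1C[Mg]Br | intermediate (not isolated)
15 | 3-[(tert-butyldimethylsilyl)oxy]-1-[(1R,3R)-3-methyl-2-methylidenecyclohexyl]but-3-en-2-one | C=C1[C@H](C)CCC[C@@H]1CC(=O)C(=C)O[Si](C)(C)C(C)(C)C | intermediate (key-step precursor)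
16 | (3S,4aS,5R,8aR)-3-[(tert-butyldimethylsilyl)oxy]-4a,5-dimethyloctahydronaphthalen-2(1H)-one; trans-fused, 7α-silyloxy epimer drawn | C[C@@H]1CCC[C@@H]2CC(=O)[C@@H](O[Si](C)(C)C(C)(C)C)C[C@@]12C | intermediate (key-step product)
17 | 7α-[(tert-butyldimethylsilyl)oxy]-8,8-(ethylenedioxy)-4β,5β-dimethyl-10α-H-decalin | C[C@@H]1CCC[C@@H]2CC3(OCCO3)[C@@H](O[Si](C)(C)C(C)(C)C)C[C@@]12C | intermediate
18 | 8,8-(ethylenedioxy)-4β,5β-dimethyl-10α-H-decalin-7α-ol | C[C@@H]1CCC[C@@H]2CC3(OCCO3)[C@@H](O)C[C@@]12C | intermediate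
19 | 8,8-(ethylenedioxy)-4β,5β-dimethyl-10α-H-decalin-7-one | C[C@@H]1CCC[C@@H]2CC3(OCCO3)C(=O)C[C@@]12C | intermediate
20 | 2-bromoprop-2-en-1-ol | C=C(Br)CO | starting material
21 | [(2-bromoprop-2-en-1-yl)oxy]tri(propan-2-yl)silane | C=C(Br)CO[Si](C(C)C)(C(C)C)C(C)C | intermediate
22 | {3-[(triisopropylsilyl)oxy]prop-1-en-2-yl}lithium | [Li]C(=C)CO[Si](C(C)C)(C(C)C)C(C)C | intermediate (not isolated)
23 | 8,8-(ethylenedioxy)-4β,5β-dimethyl-7α-{3-[(triisopropylsilyl)oxy]prop-1-en-2-yl}-10α-H-decalin-7β-ol | C[C@@H]1CCC[C@@H]2CC3(OCCO3)[C@@](O)(C(=C)CO[Si](C(C)C)(C(C)C)C(C)C)C[C@@]12C | intermediate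
24 | 7β-hydroxy-4β,5β-dimethyl-7α-{3-[(triisopropylsilyl)oxy]prop-1-en-2-yl}-10α-H-decalin-8-one | C[C@@H]1CCC[C@@H]2CC(=O)[C@@](O)(C(=C)CO[Si](C(C)C)(C(C)C)C(C)C)C[C@@]12C | intermediate
25 | 7β-hydroxy-12-[(triisopropylsilyl)oxy]eremophila-9,11(13)-dien-8-one | C[C@@H]1CCCC2=CC(=O)[C@@](O)(C(=C)CO[Si](C(C)C)(C(C)C)C(C)C)C[C@@]12C | intermediate
26 | 7β,8-bis[(trimethylsilyl)oxy]-12-[(triisopropylsilyl)oxy]eremophila-1(10),8,11(13)-triene | C[C@@H]1CCC=C2C=C(O[Si](C)(C)C)[C@@](O[Si](C)(C)C)(C(=C)CO[Si](C(C)C)(C(C)C)C(C)C)C[C@@]12C | intermediate (not isolated)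
27 | 7β-hydroxy-12-[(triisopropylsilyl)oxy]eremophila-1,9,11(13)-trien-8-one | C[C@@H]1CC=CC2=CC(=O)[C@@](O)(C(=C)CO[Si](C(C)C)(C(C)C)C(C)C)C[C@@]12C | intermediate
28 | dipotassium salt (7-alkoxide, 8-trienolate) of 27 | [K+].[K+].C[C@@H]1C=CC=C2C=C([O-])[C@@]([O-])(C(=C)CO[Si](C(C)C)(C(C)C)C(C)C)C[C@@]12C | intermediate (not isolated)
29 | 7β-hydroxy-12-[(triisopropylsilyl)oxy]eremophila-1(10),2,11(13)-trien-8-one | C[C@@H]1C=CC=C2CC(=O)[C@@](O)(C(=C)CO[Si](C(C)C)(C(C)C)C(C)C)C[C@@]12C | intermediate
30 | 3α,10α-epidioxy-7β-hydroxy-12-[(triisopropylsilyl)oxy]eremophila-1,11(13)-dien-8-one | C[C@@H]1[C@@H]3C=C[C@]2(OO3)CC(=O)[C@@](O)(C(=C)CO[Si](C(C)C)(C(C)C)C(C)C)C[C@@]12C | intermediate (not isolated)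
31 | 3α-hydroperoxy-7β-hydroxy-12-[(triisopropylsilyl)oxy]eremophila-1,9,11(13)-trien-8-one | C[C@@H]1[C@@H](OO)C=CC2=CC(=O)[C@@](O)(C(=C)CO[Si](C(C)C)(C(C)C)C(C)C)C[C@@]12C | intermediate (not isolated)
32 | 3α,7β-dihydroxy-12-[(triisopropylsilyl)oxy]eremophila-1,9,11(13)-trien-8-one | C[C@@H]1[C@@H](O)C=CC2=CC(=O)[C@@](O)(C(=C)CO[Si](C(C)C)(C(C)C)C(C)C)C[C@@]12C | intermediate
33 | (R)-2-methylbutanoic acid | CC[C@@H](C)C(=O)O | starting material
34 | (R)-2-methylbutan-1-ol | CC[C@@H](C)CO | intermediate
35 | (R)-2-methylbutanal | CC[C@@H](C)C=O | intermediate (not isolated)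
36 | (2E,4R)-2,4-dimethylhex-2-enal | O=C/C(C)=C/[C@H](C)CC | intermediate
37 | ethyl (2E,4E,6R)-4,6-dimethylocta-2,4-dienoate | CCOC(=O)/C=C/C(C)=C/[C@H](C)CC | intermediate
38 | (2E,4E,6R)-4,6-dimethylocta-2,4-dienoic acid | OC(=O)/C=C/C(C)=C/[C@H](C)CC | intermediate
39 | 7β-hydroxy-8-oxo-12-[(triisopropylsilyl)oxy]eremophila-1,9,11(13)-trien-3α-yl (2E,4E,6R)-4,6-dimethylocta-2,4-dienoate | C[C@@H]1[C@@H](OC(=O)/C=C/C(C)=C/[C@H](C)CC)C=CC2=CC(=O)[C@@](O)(C(=C)CO[Si](C(C)C)(C(C)C)C(C)C)C[C@@]12C | intermediate
40 | 7β,12-dihydroxy-8-oxoeremophila-1,9,11(13)-trien-3α-yl (2E,4E,6R)-4,6-dimethylocta-2,4-dienoate | C[C@@H]1[C@@H](OC(=O)/C=C/C(C)=C/[C@H](C)CC)C=CC2=CC(=O)[C@@](O)(C(=C)CO)C[C@@]12C | intermediate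
41 | CNP0160850.1: (3S,4S,5S,7S)-12-acetoxy-7-hydroxy-8-oxoeremophila-1,9,11(13)-trien-3-yl (2E,4E,6R)-4,6-dimethylocta-2,4-dienoate | C[C@@H]1[C@@H](OC(=O)/C=C/C(C)=C/[C@H](C)CC)C=CC2=CC(=O)[C@@](O)(C(=C)COC(C)=O)C[C@@]12C | target

**Step count**
Total: 27 steps. Longest linear sequence: 20 steps (steps 1–6, 9–13, 15–20, 25–27).

**Steps most likely to fail**

Step 10. The tertiary C5 radical may be reduced before it cyclises (net hydrogenation of the methylene), or the silyl enol ether may be solvolysed in the warm protic medium to a 1,2-dione that no longer accepts the radical at C6. The fallback sets out from 10 and returns at 16. Grignard reagent 14 is acylated with N-methoxy-N-methylprop-2-enamide to give the vinyl ketone 1-[(1R,3R)-3-methyl-2-methylidenecyclohexyl]but-3-en-2-one F1. The same Fe(acac)3/PhSiH3 cyclisation on this more electrophilic acceptor, which has no solvolysable group, should give the trans-fused ketone (4aS,5R,8aR)-4a,5-dimethyloctahydronaphthalen-2(1H)-one F2. TMSOTf/Et3N should enolise it away from the ring fusion, toward C7, as trans-fused 2-decalones do, to the trimethylsilyl enol ether F3. Rubottom oxidation (mCPBA, then dilute acid) gives the 7-hydroxy-8-ketone F4, and TBSCl/imidazole returns 16.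

Step 4. The kinetic protonation may be incompletely face-selective, or ketone 8 may epimerise during work-up, which would lower the cis purity and, through the trans isomer, the enantiomeric purity. The fallback sets out from 6 and returns at 8. Luche reduction (NaBH4, CeCl3·7H2O, MeOH, −78 °C) should deliver hydride axially and give the allylic alcohol with hydroxyl trans to the C10 side chain, (1R,2R)-2-{[(tert-butyldimethylsilyl)oxy]methyl}-6-methylidenecyclohexan-1-ol F5. Hydroxyl-directed hydrogenation with [Ir(cod)(PCy3)(py)]PF6 and H2 in CH2Cl2 adds hydrogen to C4 from the hydroxyl face, so the new methyl ends trans to the hydroxyl and cis to the side chain, giving (1S,2R,6R)-2-{[(tert-butyldimethylsilyl)oxy]methyl}-6-methylcyclohexan-1-ol F6. Dess–Martin oxidation then returns 8 without any enolate.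

Step 19. The β,γ-unsaturated ketone 29 may reconjugate to 27 during quench and work-up, or the trienolate may be protonated at C1 or C3 instead of C9, so that no ring A diene is available for step 20. The fallback sets out from 27 and returns at 32, bypassing 29–31. TMSOTf/Et3N converts 27 by ε-deprotonation at C3 into 7β,8-bis[(trimethylsilyl)oxy]-12-[(triisopropylsilyl)oxy]eremophila-1(10),2,8,11(13)-tetraene F7. Dimethyldioxirane should epoxidise its terminal C2=C3 bond from the α face, and acidic work-up opens the epoxide and removes the trimethylsilyl groups (vinylogous Rubottom oxidation) to give 32.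

**Further compounds**
F1 | step 10 | 1-[(1R,3R)-3-methyl-2-methylidenecyclohexyl]but-3-en-2-one | C=C1[C@H](C)CCC[C@@H]1CC(=O)C=C
F2 | step 10 | (4aS,5R,8aR)-4a,5-dimethyloctahydronaphthalen-2(1H)-one | C[C@@H]1CCC[C@@H]2CC(=O)CC[C@@]12C
F3 | step 10 | trimethyl{[(4aS,5R,8aR)-4a,5-dimethyl-1,4,4a,5,6,7,8,8a-octahydronaphthalen-2-yl]oxy}silane | C[C@@H]1CCC[C@@H]2CC(O[Si](C)(C)C)=CC[C@@]12C
F4 | step 10 | (4aS,5R,8aR)-3-hydroxy-4a,5-dimethyloctahydronaphthalen-2(1H)-one (C3 epimers) | C[C@@H]1CCC[C@@H]2CC(=O)C(O)C[C@@]12C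
F5 | step 4 | (1R,2R)-2-{[(tert-butyldimethylsilyl)oxy]methyl}-6-methylidenecyclohexan-1-ol | O[C@H]1C(=C)CCC[C@@H]1CO[Si](C)(C)C(C)(C)C
F6 | step 4 | (1S,2R,6R)-2-{[(tert-butyldimethylsilyl)oxy]methyl}-6-methylcyclohexan-1-ol | O[C@H]1[C@H](C)CCC[C@@H]1CO[Si](C)(C)C(C)(C)C
F7 | step 19 | 7β,8-bis[(trimethylsilyl)oxy]-12-[(triisopropylsilyl)oxy]eremophila-1(10),2,8,11(13)-tetraene | C[C@@H]1C=CC=C2C=C(O[Si](C)(C)C)[C@@](O[Si](C)(C)C)(C(=C)CO[Si](C(C)C)(C(C)C)C(C)C)C[C@@]12C
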